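At early times this flask runs on two additions that need no catalyst: substrate and coupling partner join either to target or to its isomer, while free catalyst, released from the precatalyst, interconverts those two products.

substrate 0.50 mM; coupling partner 0.350 mM; precatalyst 1.0 µM; added ligand 1.9 µM; time 20 min

* why nothing more happens at 20 min, or that something still does (all of the substrate has reacted / the coupling partner has run out first / it is still moving / forward and back rates have come level / no working catalyst is left)
* amount of target at 20 min, in percent of the substrate charged

- for a step with 2 of a species take k times the square, and two of it per event
- the reaction counts as stopped when no species that holds the substrate changes by six tenths of a point or more over the second half of the time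
- run time (flask): 20 min

    target + free catalyst ⇌ isomer of the product + free catalyst, rate k1*[free catalyst]*[target] forward; the back reaction follows from the equilibrium constant (k1 = 1.4 × 10⁵ L mol⁻¹ s⁻¹)
    free catalyst + added ligand ⇌ idle complex (K2 = 8.2 × 10⁵ L mol⁻¹, k2 = 6.9 × 10⁵ L mol⁻¹ s⁻¹)
    2 free catalyst → spent catalyst (k3 = 52000 L mol⁻¹ s⁻¹)
    substrate + coupling partner ⇌ isomer of the product (K4 = 8300 L mol⁻¹, k4 = 2400 L mol⁻¹ s⁻¹)
    substrate + coupling partner ⇌ target (K5 = 1300 L mol⁻¹, k5 = 4500 L mol⁻¹ s⁻¹)
    precatalyst ⇌ free catalyst (K6 = 2.8, k6 = 0.19 s⁻¹)

A reckoning by hand starts from the rate. In this flask the two additions together begin at 1.21 mM s⁻¹, and target takes the larger part of that rate, 65.2%, a kinetic preference. The back steps have first-order constants of 3.46 s⁻¹ for target and 0.289 s⁻¹ for the isomer, and even the smaller gives a half-life of 2.40 s, far shorter than the run of 20 min, so the answer should not depend on time. Dividing each forward rate by its back rate removes time: when they are level, target over the product of free substrate and free coupling partner equals 1300 L mol⁻¹, and the isomer over the same product equals 8300 L mol⁻¹. Total adduct over that product is therefore the balance constant, 9600 L mol⁻¹, of which target holds a share of 13.5%. The catalysed step asks for the same ratio of isomer to target.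

With 0.104 mM as the inverse of that constant, the charges give total adduct of 0.248 mM. Substrate loss then slows the forward rate by a factor of 1.98 and coupling partner loss by 3.42, together 6.77, which brings it down to 0.179 mM s⁻¹. The back steps, rising from zero, return just that much, so the net rate reaches zero with 29.2% of the coupling partner, the limiting reagent, still unbound. By this reckoning target stands at 0.0335 mM, which is 6.71% of the substrate charged.

The forecast answers on the ending: forward and back rates have come level. It puts target at 6.71%, within 6.5% to 6.9%, holding that “the catalyst, its ligand and its death change nothing at the end”. The reckoning above takes the same route to the same figure.

The simulation gives for the ending: forward and back rates have come level. It gives target at 6.71%, so the forecast stands on both answers.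

In this flask conversion of substrate ends at 49.5% through two things acting together, each a part of the reason: the running short of coupling partner, of which 29% of the charge is left, and the undoing of the isomer into substrate and coupling partner. With the shortage taken away conversion reaches 77.1%, and with that undoing struck out 69.9%. The latter run also turns the answer on the ending, and that is the change that would prove the forecast wrong, for 9600 L mol⁻¹ is the sum of two ratios of forward to back rate constants. In the neighbour flask with 0.087 mM of coupling partner, 9600 L mol⁻¹ gives 0.0700 mM of adduct and, at a share of 13.5%, target at 1.90% of the substrate charged; the computed value is 1.90%.

The constants used here are invented; what happens was integrated by code.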